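The strategy rests on ring B, the arene of the benzofuran. Its two oxygens (O1 on C7a, OMe on C4) are meta to each other and flank C3a, the carbon bonded to C3, and the side chain sits on C6. C3a is therefore C2 of a 5-substituted cyclohexane-1,3-dione, the only carbon of that surrogate that can carry a carbenoid.
Endgame: one silyl and two benzyl groups are removed. Ring D (oxolane) is opened at C3–C4 to an epoxy cinnamyl ether (Cp2TiCl radical cyclisation). That ether is cut at its allylic C–O bond into a ring B cinnamyl bromide and an epoxy alcohol from O-benzylisovanillin (ring E, Sharpless kinetic resolution).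
The cinnamyl bromide goes back by Wittig homologation to the C6 ester of a 4-methoxy-2,3-dihydrobenzofuran. Ring B goes back by O-methylation and dehydrogenation to a 4-oxo-hexahydrobenzofuran.
Key disconnection: C3–C3a and O1–C2 of ring C (dihydrofuran), a formal [3+2] annulation of the rhodium carbenoid of a 2-diazo-1,3-dione with (E)-O-benzylconiferyl pivalate (ring A, from ferulic acid).
Ring order: C (step 6), B by aromatisation (step 7), D (step 17); rings A and E are bought.

Key step: step 6

Assumption: existing models do not predict which enantiomer of the tert-leucinate catalyst leads to the (2S,3R) adduct with this alkene class; each comes from the corresponding tert-leucine, and the one that gives this adduct is chosen by trial.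
Locants: benzofuran O1, C2, C3, C3a, C4–C7, C7a; oxolane O1, C2–C5.

Step 1
Reactants: 1 3,5-dioxocyclohexane-1-carboxylic acid
Product: 2 4-diazo-3,5-dioxocyclohexane-1-carboxylic acid
Conditions: 4-acetamidobenzenesulfonyl azide (1.1 equiv), Et3N (2.5 equiv), MeCN, 0 °C → rt; then 1 M HCl
Reagents that add atoms: 4-acetamidobenzenesulfonyl azide, CC(=O)Nc1ccc(cc1)S(=O)(=O)N=[N+]=[N-]
Why: Regitz diazo transfer to the doubly activated CH2 between the two carbonyl groups, with the carboxylate as a spectator; it is run before the esterification because methylating or Fischer conditions applied to 1 would also etherify the acidic enol, whereas the diazodione has no enol left.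

Step 2
Reactants: 2 4-diazo-3,5-dioxocyclohexane-1-carboxylic acid
Product: 3 methyl 4-diazo-3,5-dioxocyclohexane-1-carboxylate
Conditions: MeI, K2CO3, DMF, rt
Reagents that add atoms: iodomethane, CI
Why: SN2 O-alkylation of the potassium carboxylate, chemoselective because C4 of 2 carries no proton and stabilised 2-diazo-1,3-diones tolerate carbonate base.

Step 3
Reactants: 4 (E)-ferulic acid
Product: 5 benzyl (E)-3-[4-(benzyloxy)-3-methoxyphenyl]prop-2-enoate
Conditions: BnBr (2.3 equiv), K2CO3, DMF, 60 °C
Reagents that add atoms: benzyl bromide, BrCc1ccccc1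
Why: Double Williamson-type O-alkylation, in which phenoxide and carboxylate are benzylated in one operation, so that the phenol is protected and a reducible ester is obtained without a separate esterification.

Step 4
Reactants: 5 benzyl (E)-3-[4-(benzyloxy)-3-methoxyphenyl]prop-2-enoate
Product: 6 (E)-3-[4-(benzyloxy)-3-methoxyphenyl]prop-2-en-1-ol
Conditions: i-Bu2AlH (3 equiv), CH2Cl2, −78 → 0 °C; aq. potassium sodium tartrate
Reagents that add atoms: none
Why: 1,2-Reduction of the unsaturated ester by i-Bu2AlH stops at the allylic alcohol and keeps the E geometry and the aryl benzyl ether.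

Step 5
Reactants: 6 (E)-3-[4-(benzyloxy)-3-methoxyphenyl]prop-2-en-1-ol
Product: 7 (E)-3-[4-(benzyloxy)-3-methoxyphenyl]prop-2-en-1-yl pivalate
Conditions: PivCl, pyridine, CH2Cl2, 0 °C → rt
Reagents that add atoms: pivaloyl chloride, CC(C)(C)C(=O)Cl
Why: Acylation of the primary allylic alcohol; an acyloxy group, unlike an allyl alkyl or silyl ether, offers the carbenoid of step 6 neither a nucleophilic oxygen for ylide formation nor a hydridic allylic C–H bond for insertion.

Step 6
Reactants: 3 methyl 4-diazo-3,5-dioxocyclohexane-1-carboxylate; 7 (E)-3-[4-(benzyloxy)-3-methoxyphenyl]prop-2-en-1-yl pivalate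
Product: 9 methyl (2S,3R)-2-[4-(benzyloxy)-3-methoxyphenyl]-4-oxo-3-[(pivaloyloxy)methyl]-2,3,4,5,6,7-hexahydro-1-benzofuran-6-carboxylate (both C6 epimers), via benzylic cation–enolate zwitterion 8 (not isolated)
Conditions: Rh2(PTTL)4 (dirhodium tetrakis[N-phthaloyl-tert-leucinate], 2 mol %) of the handedness that delivers (2S,3R)-9, 4 Å MS, PhF, 50 °C; 3 (1.5 equiv) added to 7 over 8 h
Reagents that add atoms: none
Why: Proposed new method: loss of N2 from 3 on the dirhodium carboxylate gives an electrophilic acceptor/acceptor carbenoid that is attacked by the alkene carbon of 7 bearing CH2OPiv, so that C3–C3a forms first and the positive charge develops on the benzylic carbon, stabilised by the para-benzyloxy group as in 8; the closest known reaction type is the racemic dirhodium-catalysed dihydrofuran annulation of 2-diazocyclohexane-1,3-diones with vinyl ethers and styrenes, and what is new is high enantiocontrol with an acyclic 1,2-disubstituted styrene. Ring C closes when an enolate oxygen of 8 attacks the cationic carbon (O1–C2), a 5-exo-trig closure with respect to the quinone-methide-like C=C of the cation, in which the enolate C=C ends up inside the new ring. C3 is fixed in the first C–C bond formation by the alkene face that the phthalimide walls around the carbenoid leave open, and it is not touched afterwards because only C2 becomes planar. C2 is set relative to C3 by the substrate, since rotation about C2–C3 in 8 lets the aryl group close anti to CH2OPiv, and any cis isomer can be equilibrated to trans through the same cation. The step needs regioselectivity, chemoselectivity for the alkene, trans geometry and face selectivity: the first is secured by the cation-stabilising aryl group and by the single carbenoid carbon of the dione, the second by the deactivating acyl group on the allylic oxygen, the third by the open cation, and the last rests on the catalyst alone. Closure through either of the two enantiotopic carbonyl oxygens gives the two C6 epimers, which converge in step 7.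

Step 7
Reactants: 9 methyl (2S,3R)-2-[4-(benzyloxy)-3-methoxyphenyl]-4-oxo-3-[(pivaloyloxy)methyl]-2,3,4,5,6,7-hexahydro-1-benzofuran-6-carboxylate
Product: 12 methyl (2S,3R)-2-[4-(benzyloxy)-3-methoxyphenyl]-4-hydroxy-3-[(pivaloyloxy)methyl]-2,3-dihydro-1-benzofuran-6-carboxylate, via 5-phenylselanyl ketone 10 (not isolated), via cross-conjugated dienone 11 (not isolated)
Conditions: LiN(i-Pr)2 (1.2 equiv), THF, −78 °C; PhSeBr; then 30% H2O2, pyridine, CH2Cl2, 0 °C → rt
Reagents that add atoms: benzeneselenenyl bromide, Br[Se]c1ccccc1 (its PhSe group is carried only by 10 and leaves again)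
Why: Enolate selenenylation and selenoxide syn-elimination followed by tautomerisation of 11 to the arene: kinetic deprotonation at C5 (deprotonation at C6 would be equally productive) and attack of PhSeBr anti to the C6 ester place selenium syn to H6, both C6 epimers converge, C2 and C3 are not involved, and the basic to neutral medium avoids the acid solvolysis of the p-alkoxybenzylic C2–O bond of the vinylogous ester that hot iodine in methanol would risk.

Step 8
Reactants: 12 methyl (2S,3R)-2-[4-(benzyloxy)-3-methoxyphenyl]-4-hydroxy-3-[(pivaloyloxy)methyl]-2,3-dihydro-1-benzofuran-6-carboxylate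
Product: 13 methyl (2S,3R)-2-[4-(benzyloxy)-3-methoxyphenyl]-4-methoxy-3-[(pivaloyloxy)methyl]-2,3-dihydro-1-benzofuran-6-carboxylate
Conditions: MeI, K2CO3, acetone, reflux
Reagents that add atoms: iodomethane, CI
Why: Williamson O-methylation of the only free phenol installs the C4 methoxy group, and carbonate base leaves both esters and both stereocentres untouched.

Step 9
Reactants: 13 methyl (2S,3R)-2-[4-(benzyloxy)-3-methoxyphenyl]-4-methoxy-3-[(pivaloyloxy)methyl]-2,3-dihydro-1-benzofuran-6-carboxylate
Product: 14 [(2S,3R)-2-[4-(benzyloxy)-3-methoxyphenyl]-4-methoxy-2,3-dihydro-1-benzofuran-3,6-diyl]dimethanol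
Conditions: LiAlH4, THF, 0 °C → rt
Reagents that add atoms: none
Why: Hydride reduction of both esters: a primary pivalate cannot be kept while an aryl ester is reduced, so it is removed on purpose once its task in step 6 is done, and the two alcohols formed (benzylic and aliphatic) are different enough to be told apart in step 10.

Step 10
Reactants: 14 [(2S,3R)-2-[4-(benzyloxy)-3-methoxyphenyl]-4-methoxy-2,3-dihydro-1-benzofuran-3,6-diyl]dimethanol
Product: 16 ethyl (E)-3-[(2S,3R)-2-[4-(benzyloxy)-3-methoxyphenyl]-3-(hydroxymethyl)-4-methoxy-2,3-dihydro-1-benzofuran-6-yl]prop-2-enoate, via 6-carbaldehyde 15 (not isolated)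
Conditions: activated MnO2 (15 equiv), Ph3P=CHCO2Et (1.3 equiv), CH2Cl2, rt
Reagents that add atoms: ethyl (triphenylphosphoranylidene)acetate, CCOC(=O)C=P(c1ccccc1)(c1ccccc1)c1ccccc1
Why: Tandem oxidation–Wittig olefination: MnO2 oxidises only the benzylic alcohol, the aldehyde 15 is intercepted in the flask by the stabilised ylide to give the E-cinnamate, and the aliphatic hydroxymethyl group on C3 stays free.

Step 11
Reactants: 16 ethyl (E)-3-[(2S,3R)-2-[4-(benzyloxy)-3-methoxyphenyl]-3-(hydroxymethyl)-4-methoxy-2,3-dihydro-1-benzofuran-6-yl]prop-2-enoate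
Product: 17 ethyl (E)-3-[(2S,3R)-2-[4-(benzyloxy)-3-methoxyphenyl]-3-{[(tert-butyldimethylsilyl)oxy]methyl}-4-methoxy-2,3-dihydro-1-benzofuran-6-yl]prop-2-enoate
Conditions: TBSCl, imidazole, DMF, rt
Reagents that add atoms: tert-butyldimethylsilyl chloride, CC(C)(C)[Si](C)(C)Cl
Why: Silylation of the remaining primary alcohol, needed because the bromination of step 13 and the alkoxide alkylation of step 16 would not tolerate a free hydroxyl group in this fragment.

Step 12
Reactants: 17 ethyl (E)-3-[(2S,3R)-2-[4-(benzyloxy)-3-methoxyphenyl]-3-{[(tert-butyldimethylsilyl)oxy]methyl}-4-methoxy-2,3-dihydro-1-benzofuran-6-yl]prop-2-enoate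
Product: 18 (E)-3-[(2S,3R)-2-[4-(benzyloxy)-3-methoxyphenyl]-3-{[(tert-butyldimethylsilyl)oxy]methyl}-4-methoxy-2,3-dihydro-1-benzofuran-6-yl]prop-2-en-1-ol
Conditions: i-Bu2AlH (2.5 equiv), CH2Cl2, −78 °C; aq. potassium sodium tartrate
Reagents that add atoms: none
Why: 1,2-Reduction of the cinnamate with i-Bu2AlH gives the E-allylic alcohol, and silyl and benzyl ethers are inert.

Step 13
Reactants: 18 (E)-3-[(2S,3R)-2-[4-(benzyloxy)-3-methoxyphenyl]-3-{[(tert-butyldimethylsilyl)oxy]methyl}-4-methoxy-2,3-dihydro-1-benzofuran-6-yl]prop-2-en-1-ol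
Product: 19 (2S,3R)-2-[4-(benzyloxy)-3-methoxyphenyl]-6-[(E)-3-bromoprop-1-en-1-yl]-3-{[(tert-butyldimethylsilyl)oxy]methyl}-4-methoxy-2,3-dihydro-1-benzofuran
Conditions: CBr4, PPh3, CH2Cl2, 0 °C
Reagents that add atoms: carbon tetrabromide, BrC(Br)(Br)Br
Why: Appel bromination (SN2 at the primary allylic carbon) under nearly neutral conditions; both oxygens of ring B are meta to the side chain, so the bromide is far less prone to ionise than a 4-alkoxycinnamyl bromide, and it is used without storage.

Step 14
Reactants: 20 3-(benzyloxy)-4-methoxybenzaldehyde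
Product: 21 racemic 1-[3-(benzyloxy)-4-methoxyphenyl]prop-2-en-1-ol
Conditions: CH2=CHMgBr, THF, −78 → 0 °C; aq. NH4Cl
Reagents that add atoms: vinylmagnesium bromide, C=C[Mg]Br
Why: Grignard 1,2-addition of the vinyl nucleophile to the aromatic aldehyde gives the racemic secondary allylic alcohol needed for the resolution.

Step 15
Reactants: 21 racemic 1-[3-(benzyloxy)-4-methoxyphenyl]prop-2-en-1-ol
Product: 22 (S)-[3-(benzyloxy)-4-methoxyphenyl][(2R)-oxiran-2-yl]methanol
Conditions: Ti(Oi-Pr)4 (0.3 equiv), L-(+)-DIPT (0.36 equiv), t-BuOOH (0.45 equiv), 4 Å MS, CH2Cl2, −20 °C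
Reagents that add atoms: tert-butyl hydroperoxide, CC(C)(C)OO
Why: Sharpless kinetic resolution stopped below half conversion: with L-(+)-DIPT the (R)-alcohol (aryl group in the place of the alkyl group of the standard model) is the fast-reacting enantiomer and is epoxidised anti, so that the carbinol centre, the only one of 22 that survives step 17, has the arrangement of oxolane C2 (its descriptor changes to S only because the epoxide carbon outranks the aryl group).

Step 16
Reactants: 19 (2S,3R)-2-[4-(benzyloxy)-3-methoxyphenyl]-6-[(E)-3-bromoprop-1-en-1-yl]-3-{[(tert-butyldimethylsilyl)oxy]methyl}-4-methoxy-2,3-dihydro-1-benzofuran; 22 (S)-[3-(benzyloxy)-4-methoxyphenyl][(2R)-oxiran-2-yl]methanol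
Product: 23 (2S,3R)-2-[4-(benzyloxy)-3-methoxyphenyl]-6-[(E)-3-{(S)-[3-(benzyloxy)-4-methoxyphenyl][(2R)-oxiran-2-yl]methoxy}prop-1-en-1-yl]-3-{[(tert-butyldimethylsilyl)oxy]methyl}-4-methoxy-2,3-dihydro-1-benzofuran
Conditions: NaH, n-Bu4NI (cat.), THF–DMF, 0 °C
Reagents that add atoms: none
Why: Williamson etherification of the sodium alkoxide of 22 with the allylic bromide; low temperature, an aprotic medium and a very reactive electrophile let O-alkylation outrun Payne migration of the epoxide, no stereocentre is touched, and a stereoisomer that stems from incomplete enantiopurity of either fragment is now a diastereomer that can be removed.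

Step 17
Reactants: 23 epoxy cinnamyl ether (full name in step 16)
Product: 24 [(2R,3S,4S)-2-[3-(benzyloxy)-4-methoxyphenyl]-4-({(2S,3R)-2-[4-(benzyloxy)-3-methoxyphenyl]-3-{[(tert-butyldimethylsilyl)oxy]methyl}-4-methoxy-2,3-dihydro-1-benzofuran-6-yl}methyl)oxolan-3-yl]methanol
Conditions: Cp2TiCl2 (3 equiv), Zn dust, THF, rt (gives Cp2TiCl), added to 23 in THF, rt; then 1 M HCl, 0 °C, brief
Reagents that add atoms: none
Why: Reductive epoxide opening by trivalent titanium and 5-exo-trig radical cyclisation: homolysis of the more substituted C–O bond gives the secondary β-titanoxy radical (the epoxide stereocentre is erased), which adds to the cinnamyl alkene through a chair-like transition state with the C2 aryl group pseudo-equatorial, so that the existing C2 centre sets C3 trans to it and C4 cis to C3, and the benzylic radical is reduced by a second Cp2TiCl and protonated on quench.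

Step 18
Reactants: 24 silyl-protected oxolane alcohol (full name in step 17)
Product: 25 [(2R,3S,4S)-2-[3-(benzyloxy)-4-methoxyphenyl]-4-({(2S,3R)-2-[4-(benzyloxy)-3-methoxyphenyl]-3-(hydroxymethyl)-4-methoxy-2,3-dihydro-1-benzofuran-6-yl}methyl)oxolan-3-yl]methanol
Conditions: n-Bu4NF, THF, 0 °C → rt
Reagents that add atoms: none
Why: Fluoride-induced desilylation, run before the hydrogenolysis so that the very polar target is formed only in a last step that needs no more than a filtration.

Step 19
Reactants: 25 dibenzyl ether of the target (full name in step 18)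
Product: 26 5-[(2R,3S,4S)-4-{[(2S,3R)-2-(4-hydroxy-3-methoxyphenyl)-3-(hydroxymethyl)-4-methoxy-2,3-dihydro-1-benzofuran-6-yl]methyl}-3-(hydroxymethyl)oxolan-2-yl]-2-methoxyphenol (CNP0242386.1)
Conditions: H2 (1 atm), 10% Pd/C, EtOAc–EtOH, rt, stopped when both benzyl groups are gone
Reagents that add atoms: none
Why: Catalytic hydrogenolysis of the two aryl benzyl ethers, which at atmospheric pressure in a neutral solvent are cleaved much faster than the cyclic benzylic C–O bonds of rings C and D, and no stereocentre is affected.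

Compound list
1 | 3,5-dioxocyclohexane-1-carboxylic acid | OC(=O)C1CC(=O)CC(=O)C1 | starting material
2 | 4-diazo-3,5-dioxocyclohexane-1-carboxylic acid | OC(=O)C1CC(=O)C(=[N+]=[N-])C(=O)C1 | intermediate
3 | methyl 4-diazo-3,5-dioxocyclohexane-1-carboxylate | COC(=O)C1CC(=O)C(=[N+]=[N-])C(=O)C1 | intermediate
4 | (E)-ferulic acid | COc1cc(/C=C/C(=O)O)ccc1O | starting material
5 | benzyl (E)-3-[4-(benzyloxy)-3-methoxyphenyl]prop-2-enoate | COc1cc(/C=C/C(=O)OCc2ccccc2)ccc1OCc1ccccc1 | intermediate
6 | (E)-3-[4-(benzyloxy)-3-methoxyphenyl]prop-2-en-1-ol | COc1cc(/C=C/CO)ccc1OCc1ccccc1 | intermediate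
7 | (E)-3-[4-(benzyloxy)-3-methoxyphenyl]prop-2-en-1-yl pivalate | COc1cc(/C=C/COC(=O)C(C)(C)C)ccc1OCc1ccccc1 | intermediate
8 | benzylic cation–enolate zwitterion (drawn without the metal, C3–C3a formed, ring C still open) | COC(=O)C1CC(=O)C(=C([O-])C1)[C@H](COC(=O)C(C)(C)C)[CH+]c1ccc(OCc2ccccc2)c(OC)c1 | intermediate
9 | methyl (2S,3R)-2-[4-(benzyloxy)-3-methoxyphenyl]-4-oxo-3-[(pivaloyloxy)methyl]-2,3,4,5,6,7-hexahydro-1-benzofuran-6-carboxylate, both C6 epimers | COC(=O)C1CC(=O)C2=C(C1)O[C@H](c1ccc(OCc3ccccc3)c(OC)c1)[C@H]2COC(=O)C(C)(C)C | intermediate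
10 | 5-phenylselanyl derivative of 9 | COC(=O)C1C([Se]c3ccccc3)C(=O)C2=C(C1)O[C@H](c1ccc(OCc3ccccc3)c(OC)c1)[C@H]2COC(=O)C(C)(C)C | intermediate
11 | methyl (2S,3R)-2-[4-(benzyloxy)-3-methoxyphenyl]-4-oxo-3-[(pivaloyloxy)methyl]-2,3,4,7-tetrahydro-1-benzofuran-6-carboxylate | COC(=O)C1=CC(=O)C2=C(C1)O[C@H](c1ccc(OCc3ccccc3)c(OC)c1)[C@H]2COC(=O)C(C)(C)C | intermediate
12 | methyl (2S,3R)-2-[4-(benzyloxy)-3-methoxyphenyl]-4-hydroxy-3-[(pivaloyloxy)methyl]-2,3-dihydro-1-benzofuran-6-carboxylate | COC(=O)c1cc(O)c2c(c1)O[C@H](c1ccc(OCc3ccccc3)c(OC)c1)[C@H]2COC(=O)C(C)(C)C | intermediate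
13 | methyl (2S,3R)-2-[4-(benzyloxy)-3-methoxyphenyl]-4-methoxy-3-[(pivaloyloxy)methyl]-2,3-dihydro-1-benzofuran-6-carboxylate | COC(=O)c1cc(OC)c2c(c1)O[C@H](c1ccc(OCc3ccccc3)c(OC)c1)[C@H]2COC(=O)C(C)(C)C | intermediate
14 | [(2S,3R)-2-[4-(benzyloxy)-3-methoxyphenyl]-4-methoxy-2,3-dihydro-1-benzofuran-3,6-diyl]dimethanol | OCc1cc(OC)c2c(c1)O[C@H](c1ccc(OCc3ccccc3)c(OC)c1)[C@H]2CO | intermediate
15 | (2S,3R)-2-[4-(benzyloxy)-3-methoxyphenyl]-3-(hydroxymethyl)-4-methoxy-2,3-dihydro-1-benzofuran-6-carbaldehyde | O=Cc1cc(OC)c2c(c1)O[C@H](c1ccc(OCc3ccccc3)c(OC)c1)[C@H]2CO | intermediate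
16 | ethyl (E)-3-[(2S,3R)-2-[4-(benzyloxy)-3-methoxyphenyl]-3-(hydroxymethyl)-4-methoxy-2,3-dihydro-1-benzofuran-6-yl]prop-2-enoate | CCOC(=O)/C=C/c1cc(OC)c2c(c1)O[C@H](c1ccc(OCc3ccccc3)c(OC)c1)[C@H]2CO | intermediate
17 | O-TBS ether of 16 | CCOC(=O)/C=C/c1cc(OC)c2c(c1)O[C@H](c1ccc(OCc3ccccc3)c(OC)c1)[C@H]2CO[Si](C)(C)C(C)(C)C | intermediate
18 | (E)-allylic alcohol from 17 | OC/C=C/c1cc(OC)c2c(c1)O[C@H](c1ccc(OCc3ccccc3)c(OC)c1)[C@H]2CO[Si](C)(C)C(C)(C)C | intermediate
19 | (E)-cinnamyl bromide from 18 | BrC/C=C/c1cc(OC)c2c(c1)O[C@H](c1ccc(OCc3ccccc3)c(OC)c1)[C@H]2CO[Si](C)(C)C(C)(C)C | intermediate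
20 | 3-(benzyloxy)-4-methoxybenzaldehyde | COc1ccc(C=O)cc1OCc1ccccc1 | starting material
21 | racemic 1-[3-(benzyloxy)-4-methoxyphenyl]prop-2-en-1-ol | C=CC(O)c1ccc(OC)c(OCc2ccccc2)c1 | intermediate
22 | (S)-[3-(benzyloxy)-4-methoxyphenyl][(2R)-oxiran-2-yl]methanol | O[C@@H](c1ccc(OC)c(OCc2ccccc2)c1)[C@H]1CO1 | intermediate
23 | epoxy cinnamyl ether from 19 and 22 | COc1ccc([C@H](OC/C=C/c2cc(OC)c3c(c2)O[C@H](c2ccc(OCc4ccccc4)c(OC)c2)[C@H]3CO[Si](C)(C)C(C)(C)C)[C@H]2CO2)cc1OCc1ccccc1 | intermediate
24 | (2R,3S,4S)-oxolane alcohol, O-TBS, di-O-benzyl | COc1ccc([C@@H]2OC[C@@H](Cc3cc(OC)c4c(c3)O[C@H](c3ccc(OCc5ccccc5)c(OC)c3)[C@H]4CO[Si](C)(C)C(C)(C)C)[C@H]2CO)cc1OCc1ccccc1 | intermediate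
25 | di-O-benzyl ether of the target | COc1ccc([C@@H]2OC[C@@H](Cc3cc(OC)c4c(c3)O[C@H](c3ccc(OCc5ccccc5)c(OC)c3)[C@H]4CO)[C@H]2CO)cc1OCc1ccccc1 | intermediate
26 | CNP0242386.1 | COc1ccc([C@@H]2OC[C@@H](Cc3cc(OC)c4c(c3)O[C@H](c3ccc(O)c(OC)c3)[C@H]4CO)[C@H]2CO)cc1O | target

Total step count: 19
Longest linear sequence: 15 steps (steps 3–13 and 16–19, from ferulic acid)

Steps most likely to fail

1. Step 6 (proposed new method).
- What may go wrong: the catalyst may discriminate weakly between the two alkene faces. The trans-disubstituted alkene may also capture the carbenoid slowly, so that Wolff ring contraction and attack on the electron-rich arenes gain ground.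
- Fallback: classical resolution in place of catalyst control; it sets out from 3 and 7 and comes back at 12. The annulation is run in its known racemic form with achiral Rh2(OAc)4 in refluxing PhF and gives the racemic trans adduct F1. The operations of step 7 turn it into the racemic phenol F2. The C4 phenol sits next to C3. Its acylation with (1S,4R)-camphanic chloride (Et3N, DMAP, CH2Cl2) gives the (2S,3R) aryl camphanate F3 and the (2R,3S) aryl camphanate F4, which are separated by crystallisation or chromatography. K2CO3 in MeOH at 0 °C cleaves the activated aryl ester of F3 in preference to the pivalate and delivers 12 as a single enantiomer.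

2. Step 7.
- What may go wrong: proton exchange between the enolate and the selenide, deprotonation at C7, or oxidation of the emerging phenol by the peroxide and selenium mixture.
- Fallback: soft enolisation and palladium-mediated dehydrogenation in place of strong base and peroxide; it sets out from 9 and comes back at 12. Me3SiOTf and Et3N in CH2Cl2 at 0 °C convert 9 into the 4-(trimethylsilyloxy) diene F5. Pd(OAc)2 (1 equiv) in MeCN at rt (Saegusa–Ito oxidation) gives dienone 11, which tautomerises to 12.

3. Step 17.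
- What may go wrong: a second Cp2TiCl may capture the β-titanoxy radical and eliminate it to the allyl ether before ring closure. The Lewis acidic salts may open the epoxide with chloride. The facial preference in the ring closure may be too small.
- Fallback: a tin hydride chain from a thionocarbonate in place of metal-induced epoxide opening; it sets out from 23 and comes back at 24. KOH in DMSO–H2O at 60 °C opens the epoxide at its terminal carbon to the 1,2-diol F6. 1,1′-Thiocarbonyldiimidazole in warm toluene closes the cyclic thionocarbonate F7. Slow addition of Bu3SnH and AIBN in refluxing benzene (Barton–McCombie-type fragmentation toward the secondary carbon) generates the same carbon radical free of Lewis acid and reducing metal. It cyclises 5-exo, and the benzylic radical takes hydrogen from Bu3SnH to give the stannyl thiolcarbonate F8. Dilute aqueous NaOH in THF hydrolyses F8 to 24.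

Further compounds
F1 | step 6 | racemic methyl trans-2-[4-(benzyloxy)-3-methoxyphenyl]-4-oxo-3-[(pivaloyloxy)methyl]-2,3,4,5,6,7-hexahydro-1-benzofuran-6-carboxylate (both enantiomers drawn) | COC(=O)C1CC(=O)C2=C(C1)O[C@H](c1ccc(OCc3ccccc3)c(OC)c1)[C@H]2COC(=O)C(C)(C)C.COC(=O)C1CC(=O)C2=C(C1)O[C@@H](c1ccc(OCc3ccccc3)c(OC)c1)[C@@H]2COC(=O)C(C)(C)C
F2 | step 6 | racemic methyl trans-2-[4-(benzyloxy)-3-methoxyphenyl]-4-hydroxy-3-[(pivaloyloxy)methyl]-2,3-dihydro-1-benzofuran-6-carboxylate (both enantiomers drawn) | COC(=O)c1cc(O)c2c(c1)O[C@H](c1ccc(OCc3ccccc3)c(OC)c1)[C@H]2COC(=O)C(C)(C)C.COC(=O)c1cc(O)c2c(c1)O[C@@H](c1ccc(OCc3ccccc3)c(OC)c1)[C@@H]2COC(=O)C(C)(C)C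
F3 | step 6 | (1S,4R)-camphanate of the C4 phenol, (2S,3R) series | CC1(C)[C@@]2(C)CC[C@@]1(OC2=O)C(=O)Oc1cc(C(=O)OC)cc2O[C@H](c3ccc(OCc4ccccc4)c(OC)c3)[C@@H](COC(=O)C(C)(C)C)c12
F4 | step 6 | (1S,4R)-camphanate of the C4 phenol, (2R,3S) series | CC1(C)[C@@]2(C)CC[C@@]1(OC2=O)C(=O)Oc1cc(C(=O)OC)cc2O[C@@H](c3ccc(OCc4ccccc4)c(OC)c3)[C@H](COC(=O)C(C)(C)C)c12
F5 | step 7 | methyl (2S,3R)-2-[4-(benzyloxy)-3-methoxyphenyl]-3-[(pivaloyloxy)methyl]-4-(trimethylsilyloxy)-2,3,6,7-tetrahydro-1-benzofuran-6-carboxylate | COC(=O)C1C=C(O[Si](C)(C)C)C2=C(C1)O[C@H](c1ccc(OCc3ccccc3)c(OC)c1)[C@H]2COC(=O)C(C)(C)C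
F6 | step 17 | 1,2-diol from 23 (epoxide opened by water at the terminal carbon) | COc1ccc([C@H](OC/C=C/c2cc(OC)c3c(c2)O[C@H](c2ccc(OCc4ccccc4)c(OC)c2)[C@H]3CO[Si](C)(C)C(C)(C)C)[C@H](O)CO)cc1OCc1ccccc1
F7 | step 17 | cyclic thionocarbonate of F6 | COc1ccc([C@H](OC/C=C/c2cc(OC)c3c(c2)O[C@H](c2ccc(OCc4ccccc4)c(OC)c2)[C@H]3CO[Si](C)(C)C(C)(C)C)[C@H]2COC(=S)O2)cc1OCc1ccccc1
F8 | step 17 | S-(tributylstannyl) thiolcarbonate of 24 | COc1ccc([C@@H]2OC[C@@H](Cc3cc(OC)c4c(c3)O[C@H](c3ccc(OCc5ccccc5)c(OC)c3)[C@H]4CO[Si](C)(C)C(C)(C)C)[C@H]2COC(=O)S[Sn](CCCC)(CCCC)CCCC)cc1OCc1ccccc1
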